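Target ⇐ hydrogenolysis of three benzyl ethers ⇐ double O-sulfation of a diaryl ether diol in which only the two future sulfate oxygens are free.
That diol ⇐ Baeyer–Villiger oxidation of a ring B aldehyde (latent 4-OH) plus acid loss of one MOM group on ring A (latent sulfated OH).
Key disconnection (diaryl ether C–O): aryne cine-substitution instead of an Ullmann/SNAr ipso coupling; a hindered ring B phenoxide adds to a 3,5-dioxygenated benzyne made from a 2,4-dioxygenated aryl bromide, the halogen sitting on purpose one carbon away from where the oxygen ends up.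
Ring order: no ring of the target is built; both benzene rings are bought (ring A from 3-(benzyloxy)phenol, ring B from 3,4,5-tris(benzyloxy)benzaldehyde), the ring A fragment is made first, the ring B fragment second, then they are joined.

Assumption: the target has no stereocentre (it is achiral), so there is no enantiomer to select; the two sulfated compounds at the end are written in the free-acid form of the target SMILES, are handled as sodium salts between the two ion-exchange treatments, and counter-ions are left out of the SMILES.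

Step 1
Reactants: 1 3-(benzyloxy)phenol
Product: 2 5-(benzyloxy)-2-bromophenol
Conditions: NBS (1.0 equiv), i-Pr2NH (10 mol %), CH2Cl2, 0 °C
Reagents that add atoms: N-bromosuccinimide, O=C1CCC(=O)N1Br
Why: Amine-catalysed ortho-selective electrophilic bromination of a phenol, in which the hydrogen-bonded N-bromoamine delivers bromine to the ortho carbon that is also para to the benzyloxy group (the other ortho carbon lies between two oxygens and is hindered); a regioisomeric bromide would in any case converge on the same diaryl ether in the aryne step.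

Step 2
Reactants: 2 5-(benzyloxy)-2-bromophenol
Product: 3 4-(benzyloxy)-1-bromo-2-(methoxymethoxy)benzene
Conditions: MOMCl, i-Pr2NEt, CH2Cl2, 0 °C → rt
Reagents that add atoms: chloromethyl methyl ether, COCCl
Why: O-alkylation of the phenol with an oxocarbenium-type electrophile (MOM protection) gives an acetal ether that survives strong base and peracid and is later removed by acid without touching benzyl ethers.

Step 3
Reactants: 4 3,4,5-tris(benzyloxy)benzaldehyde
Product: 5 3,5-bis(benzyloxy)-4-hydroxybenzaldehyde
Conditions: MgBr2·OEt2 (3 equiv), toluene–Et2O 5:1, 75 °C; 1 M HCl work-up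
Reagents that add atoms: none
Why: Chelation-controlled Lewis-acid ether cleavage, as in the classical selective 4-O-dealkylation of 3,4,5-trialkoxybenzaldehydes: the central benzyloxy group is twisted out of conjugation, is flanked by two oxygens that hold the magnesium ion, and leaves as the phenoxide para to the formyl group, so bromide attacks its benzylic carbon (SN2) in preference to the outer two.

Step 4
Reactants: 5 3,5-bis(benzyloxy)-4-hydroxybenzaldehyde
Product: 6 2,6-bis(benzyloxy)-4-(1,3-dioxolan-2-yl)phenol
Conditions: ethylene glycol (5 equiv), TsOH·H2O (5 mol %), toluene, reflux, Dean–Stark; Et3N quench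
Reagents that add atoms: ethylene glycol, OCCO
Why: Acid-catalysed acetalisation with azeotropic removal of water masks the formyl group, the only function that would not survive the lithium amide and aryllithium species of the next step, as a 1,3-dioxolane.

Step 5
Reactants: 6 2,6-bis(benzyloxy)-4-(1,3-dioxolan-2-yl)phenol; 3 4-(benzyloxy)-1-bromo-2-(methoxymethoxy)benzene (1.5 equiv)
Product: 9 3,5-bis(benzyloxy)-4-[3-(benzyloxy)-5-(methoxymethoxy)phenoxy]benzaldehyde, via aryne 7 (not isolated), via dioxolane diaryl ether 8 (not isolated)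
Conditions: lithium 2,2,6,6-tetramethylpiperidide (3.2 equiv), THF, −78 → 0 °C; then 1 M HCl–THF, rt, 30 min
Reagents that add atoms: water, O
Why: Aryne cine-substitution (elimination–addition): the hindered amide removes the proton ortho to bromine in 3 and loss of LiBr gives aryne 7, whose triple bond is polarised by the adjacent inductively withdrawing OMOM group (aryne distortion model), so the phenoxide of 6 (ortho and para carbons blocked, hence O-attack only) adds at the distal carbon, meta to both oxygens, turning the 1,2,4-pattern of 3 into the 1,3,5-pattern of ring A; the aryl anion is protonated and the dilute acid work-up hydrolyses the dioxolane while the MOM ether stays.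

Step 6
Reactants: 9 3,5-bis(benzyloxy)-4-[3-(benzyloxy)-5-(methoxymethoxy)phenoxy]benzaldehyde
Product: 11 3-(benzyloxy)-5-[2,6-bis(benzyloxy)-4-hydroxyphenoxy]phenol, via aryl formate 10 (not isolated)
Conditions: mCPBA (1.3 equiv), CH2Cl2, 0 °C → rt; aq. Na2S2O3 wash; then 3 M HCl in MeOH–THF, 50 °C
Reagents that add atoms: meta-chloroperoxybenzoic acid, O=C(OO)c1cccc(Cl)c1
Why: Baeyer–Villiger (Dakin-type) oxidation, in which the electron-rich aryl group carrying a para-aryloxy donor migrates in the Criegee intermediate to give formate 10, followed by acidic methanolysis that transesterifies the formate and cleaves the MOM acetal in the same flask, so exactly the two hydroxyls that are to be sulfated are freed while the three benzyl ethers stay.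

Step 7
Reactants: 11 3-(benzyloxy)-5-[2,6-bis(benzyloxy)-4-hydroxyphenoxy]phenol
Product: 12 3-(benzyloxy)-5-[2,6-bis(benzyloxy)-4-(sulfooxy)phenoxy]phenyl hydrogen sulfate (handled as its disodium salt)
Conditions: SO3·pyridine (6 equiv), pyridine, 40 °C; then sulfonic acid resin (Na+ form), C18 silica
Reagents that add atoms: sulfur trioxide–pyridine complex, [O-]S(=O)(=O)[n+]1ccccc1
Why: O-sulfation of phenols by sulfuryl transfer from the sulfur trioxide–amine complex, which can only reach the two unprotected hydroxyls; removal of pyridinium on the resin also prevents amine poisoning of the hydrogenolysis that follows.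

Step 8
Reactants: 12 3-(benzyloxy)-5-[2,6-bis(benzyloxy)-4-(sulfooxy)phenoxy]phenyl hydrogen sulfate
Product: 13 3-[2,6-dihydroxy-4-(sulfooxy)phenoxy]-5-hydroxyphenyl hydrogen sulfate (CNP0460023.0)
Conditions: H2 (1 atm), 10% Pd/C, MeOH–H2O 4:1, rt; then sulfonic acid resin (H+ form), H2O, 0 °C, used at once or re-neutralised for storage
Reagents that add atoms: none
Why: Heterogeneous catalytic hydrogenolysis of the three benzylic C–O bonds, to which aryl sulfate monoester anions and the diaryl ether are inert at neutral pH, followed by cold cation exchange to the free-acid form that is drawn.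

Compound list
1 | 3-(benzyloxy)phenol | Oc1cccc(OCc2ccccc2)c1 | starting material
2 | 5-(benzyloxy)-2-bromophenol | Oc1cc(OCc2ccccc2)ccc1Br | intermediate
3 | 4-(benzyloxy)-1-bromo-2-(methoxymethoxy)benzene | COCOc1cc(OCc2ccccc2)ccc1Br | intermediate
4 | 3,4,5-tris(benzyloxy)benzaldehyde | O=Cc1cc(OCc2ccccc2)c(OCc2ccccc2)c(OCc2ccccc2)c1 | starting material
5 | 3,5-bis(benzyloxy)-4-hydroxybenzaldehyde | O=Cc1cc(OCc2ccccc2)c(O)c(OCc2ccccc2)c1 | intermediate
6 | 2,6-bis(benzyloxy)-4-(1,3-dioxolan-2-yl)phenol | Oc1c(OCc2ccccc2)cc(C2OCCO2)cc1OCc1ccccc1 | intermediate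
7 | 5-(benzyloxy)-3-(methoxymethoxy)benzyne (aryne, not isolated) | COCOC1=CC(OCc2ccccc2)=CC#C1 | intermediate
8 | 2-{3,5-bis(benzyloxy)-4-[3-(benzyloxy)-5-(methoxymethoxy)phenoxy]phenyl}-1,3-dioxolane (not isolated) | COCOc1cc(OCc2ccccc2)cc(Oc2c(OCc3ccccc3)cc(C3OCCO3)cc2OCc2ccccc2)c1 | intermediate
9 | 3,5-bis(benzyloxy)-4-[3-(benzyloxy)-5-(methoxymethoxy)phenoxy]benzaldehyde | COCOc1cc(OCc2ccccc2)cc(Oc2c(OCc3ccccc3)cc(C=O)cc2OCc2ccccc2)c1 | intermediate
10 | 3,5-bis(benzyloxy)-4-[3-(benzyloxy)-5-(methoxymethoxy)phenoxy]phenyl formate (not isolated) | COCOc1cc(OCc2ccccc2)cc(Oc2c(OCc3ccccc3)cc(OC=O)cc2OCc2ccccc2)c1 | intermediate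
11 | 3-(benzyloxy)-5-[2,6-bis(benzyloxy)-4-hydroxyphenoxy]phenol | Oc1cc(OCc2ccccc2)cc(Oc2c(OCc3ccccc3)cc(O)cc2OCc2ccccc2)c1 | intermediate
12 | 3-(benzyloxy)-5-[2,6-bis(benzyloxy)-4-(sulfooxy)phenoxy]phenyl hydrogen sulfate | O=S(=O)(O)Oc1cc(OCc2ccccc2)cc(Oc2c(OCc3ccccc3)cc(OS(=O)(=O)O)cc2OCc2ccccc2)c1 | intermediate
13 | 3-[2,6-dihydroxy-4-(sulfooxy)phenoxy]-5-hydroxyphenyl hydrogen sulfate (CNP0460023.0) | O=S(=O)(O)Oc1cc(O)cc(Oc2c(O)cc(OS(=O)(=O)O)cc2O)c1 | target

Total step count: 8.
Longest linear sequence: 6 steps (steps 3 to 8 from 4; the ring A branch, steps 1, 2 and 5 to 8, is equally long).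

Steps most likely to fail

Step 5 (aryne coupling) is the main risk. The lithium phenoxide of 6 is a weak, hindered nucleophile, the amide base or its amine can add to aryne 7, and the aryllithium adduct can add to a second aryne. The fallback gives up the aryne and uses a copper-catalysed Ullmann-type ipso coupling with a bromide that carries the halogen where the oxygen must go. It sets out from 5, whose free aldehyde is tolerated so that 6 is not needed. The partner is made from commercial 5-bromobenzene-1,3-diol F1 by mono-benzylation (BnBr 1.0 equiv, K2CO3, acetone) to 3-(benzyloxy)-5-bromophenol F2 and MOM protection (MOMCl, i-Pr2NEt) to 1-(benzyloxy)-3-bromo-5-(methoxymethoxy)benzene F3. Coupling of 5 with F3 (CuI 10 mol %, picolinic acid 20 mol %, K3PO4, DMSO, 90 °C) comes back to the route at 9.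

Step 3 (selective central debenzylation) may give mixtures of mono- and bis-debenzylated aldehydes if chelation control is weaker than expected. The fallback replaces selective cleavage by selective installation, using the higher acidity of the 4-OH. It sets out from 4, which is stripped with BCl3 and pentamethylbenzene (CH2Cl2, −78 °C) to 3,4,5-trihydroxybenzaldehyde F4 (this triol can also simply be bought). Allyl bromide (1.0 equiv) with NaHCO3 in DMF alkylates the most acidic hydroxyl to give 4-(allyloxy)-3,5-dihydroxybenzaldehyde F5. BnBr and K2CO3 in DMF then give 4-(allyloxy)-3,5-bis(benzyloxy)benzaldehyde F6, and deallylation with Pd(PPh3)4 (2 mol %) and morpholine in THF comes back to the route at 5.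

Step 6 (late Baeyer–Villiger) may suffer from peracid hydroxylation of the very electron-rich ring A. The fallback moves the oxidation ahead of the coupling. It sets out from 5, which undergoes a classical Dakin oxidation (H2O2, aq. NaOH, THF, 0 °C, under N2, Na2S2O4 work-up) to 2,6-bis(benzyloxy)benzene-1,4-diol F7. MOMCl (1.0 equiv) and i-Pr2NEt react at the unhindered hydroxyl to give 2,6-bis(benzyloxy)-4-(methoxymethoxy)phenol F8. The aryne coupling with 3 under the conditions of step 5 (no acid work-up needed) gives 1-(benzyloxy)-3-[2,6-bis(benzyloxy)-4-(methoxymethoxy)phenoxy]-5-(methoxymethoxy)benzene F9, and 3 M HCl in MeOH–THF at 50 °C removes both MOM groups and comes back to the route at 11.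

Further compounds
F1 | step 5 | 5-bromobenzene-1,3-diol | Oc1cc(O)cc(Br)c1
F2 | step 5 | 3-(benzyloxy)-5-bromophenol | Oc1cc(Br)cc(OCc2ccccc2)c1
F3 | step 5 | 1-(benzyloxy)-3-bromo-5-(methoxymethoxy)benzene | COCOc1cc(Br)cc(OCc2ccccc2)c1
F4 | step 3 | 3,4,5-trihydroxybenzaldehyde | O=Cc1cc(O)c(O)c(O)c1
F5 | step 3 | 4-(allyloxy)-3,5-dihydroxybenzaldehyde | C=CCOc1c(O)cc(C=O)cc1O
F6 | step 3 | 4-(allyloxy)-3,5-bis(benzyloxy)benzaldehyde | C=CCOc1c(OCc2ccccc2)cc(C=O)cc1OCc1ccccc1
F7 | step 6 | 2,6-bis(benzyloxy)benzene-1,4-diol | Oc1cc(OCc2ccccc2)c(O)c(OCc2ccccc2)c1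
F8 | step 6 | 2,6-bis(benzyloxy)-4-(methoxymethoxy)phenol | COCOc1cc(OCc2ccccc2)c(O)c(OCc2ccccc2)c1
F9 | step 6 | 1-(benzyloxy)-3-[2,6-bis(benzyloxy)-4-(methoxymethoxy)phenoxy]-5-(methoxymethoxy)benzene | COCOc1cc(OCc2ccccc2)cc(Oc2c(OCc3ccccc3)cc(OCOC)cc2OCc2ccccc2)c1
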